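## The problem

Atom labels used throughout: C1 is the ring CH that carries the side chain, C4 the ring carbinol carbon, C5 the ring-fusion CH, C7 the ring CH that carries the carbinol carbon C11, C10 the methylated ring-fusion carbon and C9' the benzylic CH. Ring A is C1–C5 with C10, ring B is C5–C10, and α is the face of the decalin that carries the C10 methyl.

The target is a trans-fused decalin of the eudesmane type in which C1, the quaternary C10 and C5 are contiguous. C1 is joined through the acyclic benzylic centre C9' to an isobutyl group and a fully substituted diformylphloroglucinol ring. Six stereocentres must be set: C9' (R), C1 (branch α, equatorial), C4 (hydroxyl α and axial, methyl β), C5 (H β), C7 (hydroxyisopropyl α, equatorial) and C10. C9' lies outside the rings, so only an auxiliary or a reagent can fix it; once fixed it can direct C1 by 1,2-induction, and C1 is the only ring centre it touches. Inside the bicycle C10 is the pivot. With C10 fixed relative to C1, H-5 β and an equatorial C7 substituent are the thermodynamic arrangements, and the C4 carbinol follows from equatorial attack on a C4 ketone whose axial face is screened by the C10 methyl. The diformylphloroglucinol will not survive organolithium reagents, enolate bases or oxidants, and the two tertiary alcohols will not survive Lewis or strong protic acids. The arene therefore travels as its trimethyl ether and is formylated at the very end without acid. The feature that opens the key step is the C4 carbinol: it is one methyl addition away from a C4 ketone whose α-carbon is C5. If ring B is drawn as a 2,5-cyclohexadienone with its carbonyl at C7, C5 becomes an enone β-carbon, C10 carries two identical arms and is no stereocentre, and C4–C5 is a 1,4-dicarbonyl bond that an acyl anion at C4 can make by conjugate addition.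

## Retrosynthesis

**Arene endgame (29 ⇒ 28 ⇒ 27 ⇒ 26).** The three O–methyl bonds and the two aryl–CHO bonds are cut first. Electrophilic formylation with a Lewis acid would ionise both tertiary alcohols, so the formyl carbons are traced to a dibromide (27) and halogen–lithium exchange. Diol 26 has no aldehyde and a robust trimethyl ether. The forward steps must brominate only the two free ring positions, exchange twice in the presence of two alkoxides, and demethylate with a thiolate, which the formyl groups activate.

**Three methyl groups (26 ⇒ 25 ⇒ 23).** The two C11–CH3 bonds and the C4–CH3 bond are cut back to a C4 ketone and a C7 nitrile (23). A C7 ester would take both C11 methyls at once, but it would have to be equilibrated while the C4 ketone still allows C5 to move, which couples the two centres. With the nitrile, methyllithium first converts C4 into the carbinol and freezes C5. Only then is C7 equilibrated as the acetyl group of 25. The forward reactions must give equatorial attack at C4, single addition to the nitrile, and addition to an enolisable methyl ketone without loss of C7.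

**One carbon at C7 and the ring fusion (23 ⇒ 22).** The C7–C11 bond is cut to the C7 ketone of cis-fused dione 22. The C7 carbonyl sits between two methylenes, whereas C4 is flanked by the ring-fusion CH next to the quaternary carbon. A reductive cyanation should therefore choose C7. Its alkoxide base is also asked to bring C5 to the trans fusion through the C4 enolate.

**Key disconnection (22 ⇒ 21 ⇒ 20).** After the C8=C9 alkene is restored (21), the C4–C5 bond is cut. This is the only cut that makes ring B symmetrical. It removes C10 and C5 as stereocentres in one stroke and leaves a monocyclic aldehyde (20) with just C9' and C1. Cuts at C5–C10 or C9–C10 would instead form the quaternary carbon in a stereo-defining C–C bond formation. The forward reaction is a carbene-catalysed acyl anion addition to one of two enone arms that differ only in their relation to C1. In a chair-like closure the required arm places the C9' branch axial on the new ring, so the catalyst must dominate the choice.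

**Ring B (20 ⇒ 19 ⇒ 17 ⇒ 14 + 15).** The aldehyde is masked as a dioxolane (19), one ring alkene is removed (17), and the cyclohexenone is opened by a Robinson disconnection to α-methyl aldehyde 14 and methyl vinyl ketone 15. The quaternary carbon is thus made in a step where its configuration is irrelevant: 17 forms as two epimers that converge on 19. The forward steps need a Michael addition of a hindered aldehyde enolate and a dehydrogenation that spares the electron-rich benzylic C9'–H.

**C1 (14 ⇒ 10 + 11).** The C1–C2 bond is cut to enal 10 and the three-carbon acetal bromide 11, used as its Grignard reagent. Cutting C1–C10 instead would need a tertiary nucleophile. The forward conjugate addition must add to the face of the alkene away from the aryl group, the rotamer being fixed by allylic strain with the α-methyl.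

**C9' (10 ⇒ 8 ⇒ 7 ⇒ 6 ⇒ 4 + 5; 4 ⇒ 1 + 2).** The C1=C10 alkene is cut by a Wittig disconnection to alcohol 8, which comes from imide 7. The C9'–CH2 bond is cut to the arylacetyl imide 4 and methallyl bromide 5. An isobutyl halide is too unreactive for an imide enolate, hence the allylic halide and a hydrogenation (6 to 7). Imide 4 comes from the catalogue acid 1 and the oxazolidinone 2.

## Roads not taken

**Alternative 1:** a biomimetic cascade that cuts aryl–C9', C9'–C1 and C5–C10 together. In one flask 2,4,6-trihydroxybenzene-1,3-dicarbaldehyde A2 condenses with 3-methylbutanal A3 to the ortho-quinone methide A5. Its exocyclic carbon is attacked by C1 of (7S)-hedycaryol A4, the C10 cation is captured across the ring by C5, and proton loss gives the 3-ene A1.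
- Merits: three bonds and both rings in one operation, no protecting groups, C7 bought with the terpene, and the trans fusion arising from the folded ten-membered ring.
- Weak points: A4 is a scarce germacradienol that undergoes Cope rearrangement on mild warming. C9' forms by intermolecular attack on a planar quinone methide with no control element. The cation can end in more than one alkene. A1 still lacks the C4 hydroxyl, and a Markovnikov hydration with the hydroxyl on the α face would have to be done beside free phenols and aldehydes.
- Comparison: this road is far shorter than the chosen plan, and that advantage is real. The chosen plan sets against it auxiliary control of C9', a defined C4 carbinol from a ketone, and independence from A4.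

**Alternative 2:** a Prins closure of ring B that cuts C7–C8. In aqueous H2SO4 the C8 aldehyde of A6 adds to C7 of the prenyl group on C5, and water captures the C11 cation to give A7.
- Merits: ring B, the C11 carbinol and an equatorial C7 are formed in the ring-closing step itself through a chair. No equilibration at C7 or C5 is needed, and in this respect the road is better than the chosen plan.
- Weak points: A7 carries an extra C8 hydroxyl that must be removed beside a tertiary alcohol. C1 bears only an ester, so the C1–C9' bond, the aryl ring and the isobutyl group must be added late, next to the quaternary carbon, with nothing to control C9'. A6 itself needs the C1/C5/C10 triad, including the quaternary centre, built beforehand in enantiomerically defined form.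
- Comparison: the chosen plan accepts two thermodynamic corrections (C5, C7) in exchange for fixing C9' first with an auxiliary and relaying it to C1.

**Alternative 3:** a radical annulation that cuts C9–C10. The primary C9 radical from iodide A8 (Bu3SnH, AIBN) adds 6-endo to C10 of the tetrasubstituted enone, and the α-keto radical at C5 is reduced to give A9.
- Merits: the methylated quaternary carbon and ring B come from a simple alkylated cyclohexenone. The C7 ester would give the C11 carbinol with two equivalents of a methyl nucleophile in one step, shorter than the nitrile sequence chosen here. The same C4 ketone is left for the methyl addition.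
- Weak points: the facial course at C10 and the hydrogen transfer to C5 rest on substrate control from the C1 ester alone. C7 must already be set in the acyclic chain. There is no source of absolute configuration without a resolution, stoichiometric tin is needed, and the C9' centre again has to be built late from the C1 ester without control.
- Comparison: this road makes the quaternary centre more simply. The chosen plan offers catalyst control of C10 and early control of C9'.

Key step: step 10

Assumption: in step 10 one triazolium antipode is taken to deliver the acyl anion to the required enone arm; which of the two does so is not asserted.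

## Route

Step 1
Reactants: 1 2-(2,4,6-trimethoxyphenyl)acetic acid; 2 (S)-4-benzyloxazolidin-2-one
Product: 4 (S)-4-benzyl-3-[2-(2,4,6-trimethoxyphenyl)acetyl]oxazolidin-2-one, via mixed pivalic anhydride 3 (not isolated)
Conditions: PivCl, Et3N, THF, −20 °C; then 2, LiCl, 23 °C
Reagents that add atoms: none
Why: N-acylation of the oxazolidinone through a mixed anhydride is standard for arylacetic acids; no stereocentre is formed.

Step 2
Reactants: 4; 5 3-bromo-2-methylpropene
Product: 6 (S)-4-benzyl-3-[(S)-4-methyl-2-(2,4,6-trimethoxyphenyl)pent-4-enoyl]oxazolidin-2-one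
Conditions: NaN(SiMe3)2, THF, −78 °C; then 5, −78 to −40 °C
Reagents that add atoms: none
Why: Evans alkylation: the chelated Z sodium enolate is attacked by the allylic bromide on the face away from the benzyl group, which sets C9' (the descriptor is S here because the acyl carbon outranks the aryl carbon). A reactive allylic halide is used because the ortho-methoxy groups crowd the enolate carbon.

Step 3
Reactants: 6
Product: 7 (S)-4-benzyl-3-[(S)-4-methyl-2-(2,4,6-trimethoxyphenyl)pentanoyl]oxazolidin-2-one
Conditions: H2 (1 atm), Pd/C, EtOAc, 23 °C
Reagents that add atoms: none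
Why: Heterogeneous hydrogenation of the 1,1-disubstituted alkene gives the isobutyl group under neutral conditions that cannot epimerise the α-aryl imide.

Step 4
Reactants: 7
Product: 8 (S)-4-methyl-2-(2,4,6-trimethoxyphenyl)pentan-1-ol
Conditions: LiBH4, MeOH (1 equiv), Et2O, 0 °C
Reagents that add atoms: none
Why: Reductive cleavage of the imide at the exocyclic carbonyl gives the primary alcohol and returns the auxiliary; hydride reduction does not touch the α-centre.

Step 5
Reactants: 8
Product: 10 (2E,4R)-2,6-dimethyl-4-(2,4,6-trimethoxyphenyl)hept-2-enal, via aldehyde 9 (not isolated)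
Conditions: Dess–Martin periodinane, CH2Cl2, 0 to 23 °C; filter; then Ph3P=C(Me)CHO, toluene, 80 °C
Reagents that add atoms: 2-(triphenylphosphoranylidene)propanal, CC(C=O)=P(c1ccccc1)(c1ccccc1)c1ccccc1
Why: Dess–Martin oxidation followed by Wittig olefination with the stabilised formyl ylide should give the E trisubstituted enal. The α-aryl aldehyde is used crude at once so that it has little time to epimerise, and the twisted, electron-rich aryl ring makes its α-hydrogen only weakly acidic.

Step 6
Reactants: 10; 11 2-(2-bromoethyl)-1,3-dioxolane
Product: 14 (3R,4R)-3-[2-(1,3-dioxolan-2-yl)ethyl]-2,6-dimethyl-4-(2,4,6-trimethoxyphenyl)heptanal (both C2 epimers), via Grignard reagent 12 (not isolated), via silyl enol ether 13 (not isolated)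
Conditions: 11, Mg, THF, 25 °C; then CuBr·SMe2 (10 mol %), TMSCl, DMPU, THF, −78 °C, add 10; then AcOH, THF–H2O, 0 °C
Reagents that add atoms: none
Why: Copper-catalysed conjugate addition of a Grignard reagent to an enal, accelerated by chlorosilane trapping, is well established. Allylic 1,3-strain with the α-methyl holds the C9'–H bond in the alkene plane, and the nucleophile should add to the face opposite the 2,4,6-trimethoxyphenyl group, which sets C1. The epimers at the α-methyl carbon (the future C10) are of no consequence.

Step 7
Reactants: 14; 15 methyl vinyl ketone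
Product: 17 4-[(3R,4R)-1-(1,3-dioxolan-2-yl)-6-methyl-4-(2,4,6-trimethoxyphenyl)heptan-3-yl]-4-methylcyclohex-2-en-1-one (both epimers at the ring quaternary carbon), via keto aldehyde 16 (not isolated)
Conditions: 15, KOH (0.2 equiv), EtOH, 0 to 23 °C; then KOH (1 equiv), 70 °C
Reagents that add atoms: none
Why: Robinson annulation of an α,α-disubstituted aldehyde: Michael addition of the aldehyde enolate creates the quaternary carbon and intramolecular aldol condensation closes the cyclohexenone. Base is used because the dioxolane would not survive the acid-catalysed variant; the two epimers converge in step 8.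

Step 8
Reactants: 17
Product: 19 4-[(3R,4R)-1-(1,3-dioxolan-2-yl)-6-methyl-4-(2,4,6-trimethoxyphenyl)heptan-3-yl]-4-methylcyclohexa-2,5-dien-1-one, via silyl dienol ether 18 (not isolated)
Conditions: LiN(i-Pr)2, THF, −78 °C; TMSCl; then Pd(OAc)2 (1.05 equiv), MeCN, 23 °C
Reagents that add atoms: none
Why: Saegusa–Ito oxidation through the kinetic cross-conjugated silyl dienol ether is the standard route from 4,4-disubstituted cyclohexenones to cyclohexadienones. It is preferred to quinone or hypervalent-iodine dehydrogenation, which would attack the electron-rich benzylic C9'–H. The quaternary carbon is no longer a stereocentre in the product.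

Step 9
Reactants: 19
Product: 20 (4R,5R)-7-methyl-4-(1-methyl-4-oxocyclohexa-2,5-dien-1-yl)-5-(2,4,6-trimethoxyphenyl)octanal
Conditions: 1 M HCl, THF, 23 °C
Reagents that add atoms: water, O
Why: Acid hydrolysis of the dioxolane frees the C4 aldehyde. Dilute acid is far below what a dienone–phenol rearrangement needs and leaves the aryl ethers alone.

Step 10
Reactants: 20
Product: 21 cis-fused enedione: 10α-methyl-1α-[(1R)-3-methyl-1-(2,4,6-trimethoxyphenyl)butyl]-5α-H-decal-8-ene-4,7-dione (eudesmane numbering)
Conditions: cis-2-(pentafluorophenyl)-5a,10b-dihydro-4H,6H-indeno[2,1-b][1,2,4]triazolo[4,3-d][1,4]oxazin-2-ium tetrafluoroborate (20 mol %, whichever antipode gives 21), KN(SiMe3)2 (20 mol %), toluene, 23 °C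
Reagents that add atoms: none
Why: The carbene formed from the triazolium salt adds to the C4 aldehyde, proton transfer gives the Breslow intermediate (an acyl anion equivalent), and this adds 1,4 to one enone arm before the carbene is expelled, leaving the C4 ketone. The closest known reaction type is the triazolium-catalysed desymmetrising intramolecular Stetter reaction of aldehyde-tethered 4,4-disubstituted cyclohexadienones. Ring A closes in the 6-exo-trig mode. C5 is set by the tether: the acyl carbon can reach only the face of ring B that carries C1, so H-5 must end cis to the C10 methyl. C10 is set by the choice of arm, which is the catalyst's task. The step therefore needs arm selectivity, and here the substrate does not help: a chair-like closure onto the required arm puts the C9' branch axial on the new ring and the other arm puts it equatorial, so the catalyst antipode is chosen to overrule this bias. The N-pentafluorophenyl carbene suits enolisable aliphatic aldehydes, the substoichiometric base limits aldehyde enolate chemistry, and the four-carbon tether offers no smaller-ring Stetter closure.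

Step 11
Reactants: 21
Product: 22 cis-fused dione: 10α-methyl-1α-[(1R)-3-methyl-1-(2,4,6-trimethoxyphenyl)butyl]-5α-H-decalin-4,7-dione
Conditions: H2 (1 atm), Pd/C, EtOAc, 23 °C
Reagents that add atoms: none
Why: Chemoselective hydrogenation of the enone alkene; the ketones and the trimethoxyarene are untouched and no stereocentre is formed.

Step 12
Reactants: 22
Product: 23 trans-fused keto nitrile: 10α-methyl-1α-[(1R)-3-methyl-1-(2,4,6-trimethoxyphenyl)butyl]-4-oxo-5β-H-decalin-7-carbonitrile (both C7 epimers)
Conditions: TosMIC, KOt-Bu, DME, EtOH, 0 to 40 °C
Reagents that add atoms: p-toluenesulfonylmethyl isocyanide, Cc1ccc(cc1)S(=O)(=O)C[N+]#[C-]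
Why: Van Leusen reductive cyanation should take place at the C7 ketone, which lies between two methylenes, ahead of the C4 ketone next to the ring fusion (the same order of reactivity as in 3,6-diketo steroids). The alkoxide also equilibrates C5 through the C4 enolate toward the trans fusion, which avoids the axial ring bond of the cis isomer. Remaining cis-fused material is separated and returned to the base, and the C7 mixture is corrected in step 13.

Step 13
Reactants: 23
Product: 25 7α-acetyl-4α-hydroxy-4β,10α-dimethyl-1α-[(1R)-3-methyl-1-(2,4,6-trimethoxyphenyl)butyl]-5β-H-decalin, via C7-epimeric methyl ketones 24 (not isolated)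
Conditions: MeLi (4 equiv), Et2O, −78 to 0 °C; 1 M HCl, THF, 0 °C; then NaOMe (cat.), MeOH, 23 °C
Reagents that add atoms: methyllithium, [Li]C; water, O
Why: Methyllithium attacks the C4 ketone from the equatorial direction, because the axial C10 methyl blocks the α face, and so gives the axial 4α-hydroxyl. It adds once to the nitrile, and the work-up hydrolyses the resulting imine to the methyl ketone. With the ring fusion now frozen, methoxide equilibrates C7 to the equatorial (α) acetyl group.

Step 14
Reactants: 25
Product: 26 4α-hydroxy-7α-(2-hydroxypropan-2-yl)-4β,10α-dimethyl-1α-[(1R)-3-methyl-1-(2,4,6-trimethoxyphenyl)butyl]-5β-H-decalin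
Conditions: MeLi, CeCl3, THF, −78 °C
Reagents that add atoms: methyllithium, [Li]C
Why: The organocerium reagent adds to the enolisable methyl ketone without deprotonating it, so C7 is not disturbed; the free C4 hydroxyl only consumes one equivalent.

Step 15
Reactants: 26
Product: 27 dibromide: 26 with bromine at both free positions of the aryl ring (3,5-dibromo-2,4,6-trimethoxyphenyl)
Conditions: NBS (2.1 equiv), MeCN, 0 °C
Reagents that add atoms: N-bromosuccinimide, O=C1CCC(=O)N1Br
Why: Electrophilic aromatic bromination at the only two unsubstituted positions, each activated by three methoxy groups; tertiary alcohols are inert to NBS in the dark.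

Step 16
Reactants: 27
Product: 28 dialdehyde: 26 with formyl groups at both free positions of the aryl ring (3,5-diformyl-2,4,6-trimethoxyphenyl)
Conditions: t-BuLi (6.5 equiv), THF, −78 °C; DMF, −78 to 0 °C; then H2O
Reagents that add atoms: N,N-dimethylformamide, CN(C)C=O
Why: After deprotonation of both alcohols, double bromine–lithium exchange gives aryllithium sites that are each flanked and stabilised by two methoxy groups, and formylation with DMF delivers both aldehydes. No acid is involved, so the tertiary alcohols are safe.

Step 17
Reactants: 28
Product: 29 target: 5-[(1R)-1-(4α-hydroxy-7α-(2-hydroxypropan-2-yl)-4β,10α-dimethyl-5β-H-decalin-1α-yl)-3-methylbutyl]-2,4,6-trihydroxybenzene-1,3-dicarbaldehyde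
Conditions: NaSEt, DMF, 130 °C; then 1 M HCl
Reagents that add atoms: none
Why: Thiolate SN2 demethylation of aryl methyl ethers; all three methoxy groups are ortho or para to both formyl groups and therefore give good phenoxide leaving groups, and the basic conditions spare the tertiary alcohols.

## Compound list

1 | 2-(2,4,6-trimethoxyphenyl)acetic acid | OC(=O)Cc1c(OC)cc(OC)cc1OC | starting material
2 | (S)-4-benzyloxazolidin-2-one | O=C1N[C@@H](Cc2ccccc2)CO1 | starting material
3 | mixed anhydride of 1 with pivalic acid (not isolated) | CC(C)(C)C(=O)OC(=O)Cc1c(OC)cc(OC)cc1OC | intermediate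
4 | (S)-4-benzyl-3-[2-(2,4,6-trimethoxyphenyl)acetyl]oxazolidin-2-one | O=C(Cc1c(OC)cc(OC)cc1OC)N1[C@@H](Cc2ccccc2)COC1=O | intermediate
5 | 3-bromo-2-methylpropene | CC(=C)CBr | starting material
6 | (S)-4-benzyl-3-[(S)-4-methyl-2-(2,4,6-trimethoxyphenyl)pent-4-enoyl]oxazolidin-2-one | CC(=C)C[C@@H](c1c(OC)cc(OC)cc1OC)C(=O)N1[C@@H](Cc2ccccc2)COC1=O | intermediate
7 | (S)-4-benzyl-3-[(S)-4-methyl-2-(2,4,6-trimethoxyphenyl)pentanoyl]oxazolidin-2-one | CC(C)C[C@@H](c1c(OC)cc(OC)cc1OC)C(=O)N1[C@@H](Cc2ccccc2)COC1=O | intermediate
8 | (S)-4-methyl-2-(2,4,6-trimethoxyphenyl)pentan-1-ol | CC(C)C[C@@H](c1c(OC)cc(OC)cc1OC)CO | intermediate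
9 | (S)-4-methyl-2-(2,4,6-trimethoxyphenyl)pentanal (not isolated) | CC(C)C[C@@H](c1c(OC)cc(OC)cc1OC)C=O | intermediate
10 | (2E,4R)-2,6-dimethyl-4-(2,4,6-trimethoxyphenyl)hept-2-enal | CC(C)C[C@@H](c1c(OC)cc(OC)cc1OC)/C=C(\C)C=O | intermediate
11 | 2-(2-bromoethyl)-1,3-dioxolane | BrCCC1OCCO1 | starting material
12 | [2-(1,3-dioxolan-2-yl)ethyl]magnesium bromide (not isolated) | Br[Mg]CCC1OCCO1 | intermediate
13 | trimethylsilyl enol ether of 14, E/Z mixture (not isolated) | CC(C)C[C@@H](c1c(OC)cc(OC)cc1OC)[C@@H](CCC2OCCO2)C(C)=CO[Si](C)(C)C | intermediate
14 | (3R,4R)-3-[2-(1,3-dioxolan-2-yl)ethyl]-2,6-dimethyl-4-(2,4,6-trimethoxyphenyl)heptanal, both C2 epimers | CC(C)C[C@@H](c1c(OC)cc(OC)cc1OC)[C@@H](CCC2OCCO2)C(C)C=O | intermediate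
15 | methyl vinyl ketone (but-3-en-2-one) | CC(=O)C=C | starting material
16 | (3R,4R)-3-[2-(1,3-dioxolan-2-yl)ethyl]-2,6-dimethyl-2-(3-oxobutyl)-4-(2,4,6-trimethoxyphenyl)heptanal, both C2 epimers (not isolated) | CC(C)C[C@@H](c1c(OC)cc(OC)cc1OC)[C@@H](CCC2OCCO2)C(C)(C=O)CCC(C)=O | intermediate
17 | 4-[(3R,4R)-1-(1,3-dioxolan-2-yl)-6-methyl-4-(2,4,6-trimethoxyphenyl)heptan-3-yl]-4-methylcyclohex-2-en-1-one, both epimers at ring C4 | CC(C)C[C@@H](c1c(OC)cc(OC)cc1OC)[C@@H](CCC2OCCO2)C3(C)C=CC(=O)CC3 | intermediate
18 | 2-trimethylsilyloxy-1,3-diene from 17 by deprotonation at the ring CH2 next to the carbonyl (not isolated) | CC(C)C[C@@H](c1c(OC)cc(OC)cc1OC)[C@@H](CCC2OCCO2)C3(C)C=CC(O[Si](C)(C)C)=CC3 | intermediate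
19 | 4-[(3R,4R)-1-(1,3-dioxolan-2-yl)-6-methyl-4-(2,4,6-trimethoxyphenyl)heptan-3-yl]-4-methylcyclohexa-2,5-dien-1-one | CC(C)C[C@@H](c1c(OC)cc(OC)cc1OC)[C@@H](CCC2OCCO2)C3(C)C=CC(=O)C=C3 | intermediate
20 | (4R,5R)-7-methyl-4-(1-methyl-4-oxocyclohexa-2,5-dien-1-yl)-5-(2,4,6-trimethoxyphenyl)octanal | CC(C)C[C@@H](c1c(OC)cc(OC)cc1OC)[C@@H](CCC=O)C2(C)C=CC(=O)C=C2 | intermediate
21 | cis-fused 10α-methyl-1α-[(1R)-3-methyl-1-(2,4,6-trimethoxyphenyl)butyl]-5α-H-decal-8-ene-4,7-dione | CC(C)C[C@@H](c1c(OC)cc(OC)cc1OC)[C@H]1CCC(=O)[C@@H]2CC(=O)C=C[C@]12C | intermediate
22 | cis-fused 10α-methyl-1α-[(1R)-3-methyl-1-(2,4,6-trimethoxyphenyl)butyl]-5α-H-decalin-4,7-dione | CC(C)C[C@@H](c1c(OC)cc(OC)cc1OC)[C@H]1CCC(=O)[C@@H]2CC(=O)CC[C@]12C | intermediate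
23 | trans-fused 10α-methyl-1α-[(1R)-3-methyl-1-(2,4,6-trimethoxyphenyl)butyl]-4-oxo-5β-H-decalin-7-carbonitrile, both C7 epimers | CC(C)C[C@@H](c1c(OC)cc(OC)cc1OC)[C@H]1CCC(=O)[C@H]2CC(C#N)CC[C@]12C | intermediate
24 | 7-acetyl-4α-hydroxy-4β,10α-dimethyl-1α-[(1R)-3-methyl-1-(2,4,6-trimethoxyphenyl)butyl]-5β-H-decalin, both C7 epimers (not isolated) | CC(C)C[C@@H](c1c(OC)cc(OC)cc1OC)[C@H]1CC[C@@](C)(O)[C@H]2CC(C(C)=O)CC[C@]12C | intermediate
25 | 7α-acetyl-4α-hydroxy-4β,10α-dimethyl-1α-[(1R)-3-methyl-1-(2,4,6-trimethoxyphenyl)butyl]-5β-H-decalin | CC(C)C[C@@H](c1c(OC)cc(OC)cc1OC)[C@H]1CC[C@@](C)(O)[C@H]2C[C@@H](C(C)=O)CC[C@]12C | intermediate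
26 | 4α-hydroxy-7α-(2-hydroxypropan-2-yl)-4β,10α-dimethyl-1α-[(1R)-3-methyl-1-(2,4,6-trimethoxyphenyl)butyl]-5β-H-decalin | CC(C)C[C@@H](c1c(OC)cc(OC)cc1OC)[C@H]1CC[C@@](C)(O)[C@H]2C[C@@H](C(C)(C)O)CC[C@]12C | intermediate
27 | 3,5-dibromo-2,4,6-trimethoxyphenyl analogue of 26 | CC(C)C[C@@H](c1c(OC)c(Br)c(OC)c(Br)c1OC)[C@H]1CC[C@@](C)(O)[C@H]2C[C@@H](C(C)(C)O)CC[C@]12C | intermediate
28 | 3,5-diformyl-2,4,6-trimethoxyphenyl analogue of 26 | CC(C)C[C@@H](c1c(OC)c(C=O)c(OC)c(C=O)c1OC)[C@H]1CC[C@@](C)(O)[C@H]2C[C@@H](C(C)(C)O)CC[C@]12C | intermediate
29 | 5-[(1R)-1-(4α-hydroxy-7α-(2-hydroxypropan-2-yl)-4β,10α-dimethyl-5β-H-decalin-1α-yl)-3-methylbutyl]-2,4,6-trihydroxybenzene-1,3-dicarbaldehyde | CC(C)C[C@@H](c1c(O)c(C=O)c(O)c(C=O)c1O)[C@H]1CC[C@@](C)(O)[C@H]2C[C@@H](C(C)(C)O)CC[C@]12C | target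

## Step count and least certain steps

Total steps: 17. Longest linear sequence: 17 steps (the route is linear from 1).

**Step 10 (key step).** The most likely failure is poor arm selectivity. The catalyst's facial preference is opposed by the substrate's own preference for a chair-like closure with the C9' branch equatorial, which leads to the wrong C10 epimer. The pairing is then mismatched and the selectivity erodes. A slow six-ring closure would also give the aldehyde time for enolate side reactions.
Fallback, from 19 back to 22: the two arms are told apart before ring A is closed. Copper-hydride conjugate reduction of 19 with a chiral bisphosphine (Cu(OAc)2, (R)- or (S)-DTBM-SEGPHOS, (EtO)2MeSiH, t-BuOH, toluene) saturates one arm in an intermolecular step where the bias from C1 is small, and gives the single C10 epimer of the cyclohexenone acetal F1. Hydrolysis with 1 M HCl in THF frees the enone aldehyde F2. An achiral triazolium carbene then has only one enone to add to, and the same 6-exo Stetter closure gives 22 directly, so step 11 is no longer needed.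

**Step 6.** The most likely failure is low facial selectivity at C1. The 1,2-induction rests only on the size difference between the aryl ring and the isobutyl chain in an acyclic enal, and coordination of copper to an ortho-methoxy group could erode it.
Fallback, from 10 back to 14: the face is chosen by an auxiliary instead. Condensation of 10 with tert-butyl L-tert-leucinate (or the D ester, whichever addresses the required face) gives the unsaturated aldimine F3. Copper-free addition of Grignard reagent 12, directed by chelation of magnesium between the imine nitrogen and the ester carbonyl, gives the saturated aldimine F4. Aqueous citric acid in the work-up hydrolyses F4 to 14 and returns the amino ester.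

**Step 7.** The most likely failure is that the Michael addition does not compete. The enolate carbon is flanked by a methyl group and the doubly branched C1, so polymerisation of methyl vinyl ketone and self-condensation of the aldehyde can outrun it.
Fallback, from 14 back to 17: the preformed potassium enolate of 14 (KH, THF) is added under aprotic conditions to 3-(trimethylsilyl)but-3-en-2-one, whose adduct is a stabilised α-silyl enolate that cannot initiate polymerisation. This gives the silylated keto aldehyde F5. KOH in methanol then removes the silyl group and effects the aldol condensation to 17.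

**Step 12.** The most likely failure is loss of site selectivity, with TosMIC also attacking the C4 ketone. In addition, the equilibration at C5 is not expected to be complete and will need recycling of cis-fused material.
Fallback, from 22 back to 25: the more reactive carbonyl is masked first. Ethylene glycol and TsOH in refluxing benzene ketalise C7 under thermodynamic control while the acid equilibrates C5, giving the trans-fused keto ketal F6. MeLi with CeCl3 adds to C4 to give the carbinol ketal F7. Aqueous acid frees the hydroxy ketone F8. Van Leusen cyanation on this single ketone gives the hydroxy nitrile F9. MeLi and then NaOMe, as in step 13, return 25.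

**Step 16.** The most likely failure is an incomplete second exchange. The polyanion (two alkoxides and then an aryllithium) is poorly soluble, and proton capture would leave monoaldehyde or debrominated material.
Fallback, from 27 back to 28: Suzuki–Miyaura coupling of 27 with CH2=CHBF3K (Pd(OAc)2, SPhos, K3PO4, toluene–water, 90 °C) gives the divinyl arene F10. Lemieux–Johnson cleavage (OsO4 cat., NaIO4, 2,6-lutidine, dioxane–water) gives 28 without organolithium reagents.

## Further compounds

F1 | step 10 | single C10 epimer of 17 with the enone on the arm that becomes C5=C6 | CC(C)C[C@@H](c1c(OC)cc(OC)cc1OC)[C@@H](CCC2OCCO2)[C@]3(C)C=CC(=O)CC3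
F2 | step 10 | enone aldehyde from F1 | CC(C)C[C@@H](c1c(OC)cc(OC)cc1OC)[C@@H](CCC=O)[C@]2(C)C=CC(=O)CC2
F3 | step 6 | aldimine of 10 with tert-butyl L-tert-leucinate | CC(C)C[C@@H](c1c(OC)cc(OC)cc1OC)/C=C(\C)/C=N/[C@@H](C(C)(C)C)C(=O)OC(C)(C)C
F4 | step 6 | saturated aldimine after addition of 12 | CC(C)C[C@@H](c1c(OC)cc(OC)cc1OC)[C@@H](CCC2OCCO2)C(C)/C=N/[C@@H](C(C)(C)C)C(=O)OC(C)(C)C
F5 | step 7 | α-silylated keto aldehyde | CC(C)C[C@@H](c1c(OC)cc(OC)cc1OC)[C@@H](CCC2OCCO2)C(C)(C=O)CC([Si](C)(C)C)C(C)=O
F6 | step 12 | trans-fused 4-ketone with C7 as ethylene ketal | CC(C)C[C@@H](c1c(OC)cc(OC)cc1OC)[C@H]2CCC(=O)[C@H]3CC4(OCCO4)CC[C@]23C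
F7 | step 12 | 4α-hydroxy-4β-methyl C7 ethylene ketal | CC(C)C[C@@H](c1c(OC)cc(OC)cc1OC)[C@H]2CC[C@@](C)(O)[C@H]3CC4(OCCO4)CC[C@]23C
F8 | step 12 | 4α-hydroxy-4β-methyl 7-ketone | CC(C)C[C@@H](c1c(OC)cc(OC)cc1OC)[C@H]2CC[C@@](C)(O)[C@H]3CC(=O)CC[C@]23C
F9 | step 12 | 4α-hydroxy-4β-methyl 7-carbonitrile, both C7 epimers | CC(C)C[C@@H](c1c(OC)cc(OC)cc1OC)[C@H]2CC[C@@](C)(O)[C@H]3CC(C#N)CC[C@]23C
F10 | step 16 | 3,5-divinyl-2,4,6-trimethoxyphenyl analogue of 26 | CC(C)C[C@@H](c1c(OC)c(C=C)c(OC)c(C=C)c1OC)[C@H]2CC[C@@](C)(O)[C@H]3C[C@@H](C(C)(C)O)CC[C@]23C
A1 | alternative 1 | 3-ene cascade product (target without the C4 hydroxyl) | CC(C)C[C@@H](c1c(O)c(C=O)c(O)c(C=O)c1O)[C@H]1CC=C(C)[C@H]2C[C@@H](C(C)(C)O)CC[C@]12C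
A2 | alternative 1 | 2,4,6-trihydroxybenzene-1,3-dicarbaldehyde | O=Cc1c(O)cc(O)c(C=O)c1O
A3 | alternative 1 | 3-methylbutanal | CC(C)CC=O
A4 | alternative 1 | (7S)-hedycaryol | C/C1=C\C[C@@H](C(C)(C)O)CC/C(C)=C/CC1
A5 | alternative 1 | ortho-quinone methide from A2 and A3 | CC(C)CC=C1C(=O)C(C=O)=C(O)C(C=O)=C1O
A6 | alternative 2 | Prins precursor with C8 aldehyde and prenyl group on C5 | CCOC(=O)[C@H]1CCC(=O)[C@@H](CC=C(C)C)[C@]1(C)CC=O
A7 | alternative 2 | trans-decalone with C11 carbinol and C8 hydroxyl | CCOC(=O)[C@H]1CCC(=O)[C@H]2C[C@@H](C(C)(C)O)[C@H](O)C[C@]12C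
A8 | alternative 3 | iodide on a tetrasubstituted cyclohexenone | CCOC(=O)[C@H]1CCC(=O)C(C[C@H](CCI)C(=O)OC)=C1C
A9 | alternative 3 | trans-decalone diester | CCOC(=O)[C@H]1CCC(=O)[C@H]2C[C@@H](C(=O)OC)CC[C@]12C
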